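**Retrosynthetic overview**
1. The strategy rests on ring C (C13–C14–C15–C16–C20–C19): quaternary spiro C13 sits next to the C14 ketone, and the C16–O and C19–C18 bonds are cis. This pattern is a bicyclo[2.2.2]octenone in disguise, whose etheno bridge C17=C18 delivers C18.
2. Key disconnection: C15–C16 and C19–C20, by [4+2] addition of the isobutyraldehyde silyl enol ether 10 to the 6,6-disubstituted cyclohexa-2,4-dienone 8. C13 in 8 is set by asymmetric Birch reduction–alkylation of a 2-methoxybenzamide.
3. Ring D (tetrahydrofuran C16–O–C18–C19–C20): ozonolysis of the bridge, loss of the C15 formyl group (C17), lactol formation and reduction.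
4. Ring B (δ-lactone): intramolecular Horner–Wadsworth–Emmons reaction between the C13 formyl group (former amide carbon C1) and a phosphonoacetate on C12–O. Ring A: Diels–Alder reaction of that enelactone with 2-silyloxybutadiene.
5. Side chain: iridium-catalysed branched allylation at C4, removal of the C5 ketone, oxidative cleavage to the acid. Order of ring formation: C, D, B, A.

Key step: step 6

Numbering used throughout: ring A C1–C6 (C1 bound to C13, C2 bears lactone carbonyl C11, C4 bears side chain C7 with methyl C8 and carboxyl C9); ring B C13–C1–C2–C11(=O)–O–C12; ring C C13–C14(=O)–C15–C16–C20(Me2)–C19; ring D C16–O–C18–C19–C20; C17 is the etheno carbon on C15 that is later lost.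

Assumption: the amide enolate of step 2 is taken to be alkylated in the facial sense usual for 2-methoxybenzamides of this auxiliary, giving the (R) quaternary carbon drawn; if the opposite sense holds, (S)-2-(methoxymethyl)pyrrolidine is used instead.

**Step 1**
Reactants: 1 2-methoxybenzoyl chloride; 2 (R)-2-(methoxymethyl)pyrrolidine
Product: 3 (R)-(2-methoxyphenyl)[2-(methoxymethyl)pyrrolidin-1-yl]methanone
Conditions: Et3N, CH2Cl2, 0 to 23 °C
Reagents that add atoms: none
Why: Schotten–Baumann-type N-acylation of the secondary amine by the acid chloride; no stereocentre is touched.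

**Step 2**
Reactants: 3 benzamide; 4 benzyl chloromethyl ether
Product: 5 [(R)-1-(benzyloxymethyl)-2-methoxycyclohexa-2,5-dien-1-yl][(R)-2-(methoxymethyl)pyrrolidin-1-yl]methanone
Conditions: K, NH3/THF, t-BuOH (1 equiv), −78 °C; piperylene; then 4, −78 °C
Reagents that add atoms: none
Why: Birch reduction–alkylation: the chelated potassium amide enolate formed by reduction and C17 protonation should be alkylated at the ipso carbon on the face away from the auxiliary side chain, which sets quaternary C13.

**Step 3**
Reactants: 5 dienyl methyl ether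
Product: 6 (R)-2-(benzyloxymethyl)-2-[(R)-2-(methoxymethyl)pyrrolidine-1-carbonyl]cyclohex-3-en-1-one
Conditions: 1 M HCl, THF, 23 °C
Reagents that add atoms: water, O
Why: Acid hydrolysis of the methyl enol ether to the C14 ketone; the C18=C19 alkene cannot move into conjugation through quaternary C13, and C13 is not enolisable.

**Step 4**
Reactants: 6 β,γ-unsaturated ketone
Product: 8 (R)-6-(benzyloxymethyl)-6-[(R)-2-(methoxymethyl)pyrrolidine-1-carbonyl]cyclohexa-2,4-dien-1-one, via trimethylsilyl enol ether 7 (not isolated)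
Conditions: LDA, Me3SiCl, THF, −78 °C; then Pd(OAc)2, MeCN, 23 °C
Reagents that add atoms: chlorotrimethylsilane, C[Si](C)(C)Cl (its atoms stay only in 7)
Why: Saegusa–Ito oxidation: C15 is the only enolisable position, and β-hydride elimination of the doubly allylic C17–H from the palladium enolate should give the linearly conjugated 2,4-dienone.

**Step 5**
Reactants: 9 isobutyraldehyde
Product: 10 tert-butyldimethyl(2-methylprop-1-enyloxy)silane
Conditions: t-BuMe2SiOTf, Et3N, CH2Cl2, 0 to 23 °C
Reagents that add atoms: tert-butyldimethylsilyl trifluoromethanesulfonate, CC(C)(C)[Si](C)(C)OS(=O)(=O)C(F)(F)F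
Why: Soft enolisation and O-silylation of the aldehyde (silyl enol ether formation); the alkene has no E/Z issue.

**Step 6**
Reactants: 8 cyclohexa-2,4-dienone; 10 silyl enol ether
Product: 11 3-(benzyloxymethyl)-7-(tert-butyldimethylsilyloxy)-8,8-dimethyl-3-[(R)-2-(methoxymethyl)pyrrolidine-1-carbonyl]bicyclo[2.2.2]oct-5-en-2-one (C16–OSi syn to the C17=C18 etheno bridge; carboxamide on C13 syn to that bridge; CH2OBn syn to the C16–C20 bridge)
Conditions: 10 (8 equiv), BHT, CH2Cl2, 13 kbar, 35 °C
Reagents that add atoms: none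
Why: The linearly conjugated dienone 8 serves as the electron-poor 4π unit (C15=C17–C18=C19) and enol ether 10 as the electron-rich 2π unit in a concerted, asynchronous inverse-electron-demand Diels–Alder reaction; the closest known type is the cycloaddition of 6,6-disubstituted cyclohexa-2,4-dienones (masked o-benzoquinones) with enol ethers. The carbocyclic ring C (C13–C14–C15–C16–C20–C19) is closed by suprafacial formation of both C15–C16 and C19–C20 in the [4+2] event, which leaves C17=C18 as the etheno bridge of a bicyclo[2.2.2]octenone. Regiochemistry follows from the frontier orbitals: the nucleophilic CMe2 terminus joins C19, the δ-carbon with the largest LUMO coefficient, so the oxygen-bearing carbon becomes C16 next to C15. C16 is set by the endo orientation of the silyloxy group (under the diene and away from the C14 carbonyl dipole), which places it syn to the etheno bridge and so cis to the future C18. C15 and C19 follow from the face of addition, which the preset C13 centre controls: the enol ether should approach anti to the twisted tertiary carboxamide and syn to the slimmer CH2OBn arm. High pressure is chosen because a fully substituted carbon has to bond next to a quaternary centre and the dienone would otherwise dimerise.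

**Step 7**
Reactants: 11 bicyclo[2.2.2]octenone
Product: 13 keto aldehyde of ring C (C14 ketone; C15 CH2; C16 OSiMe2t-Bu; C19 bearing the C18 formyl group cis to the C16 oxygen), via dialdehyde 12 (not isolated)
Conditions: O3, CH2Cl2/MeOH, −78 °C; Me2S; then K2CO3, MeOH, 0 °C
Reagents that add atoms: ozone, [O-][O+]=O
Why: Ozonolysis of the strained etheno bridge gives formyl groups on C15 and C19, and the C15 formyl group (C17), being β to the C14 ketone, is removed as methyl formate by retro-Claisen cleavage; C19 should keep its configuration because enolisation between two quaternary carbons is slow.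

**Step 8**
Reactants: 13 silyloxy keto aldehyde
Product: 14 lactol (7-hydroxy-6-oxabicyclo[3.2.1]octan-3-one core; mixture at C18)
Conditions: HF·pyridine, THF, 0 to 23 °C
Reagents that add atoms: none
Why: Fluoride-mediated desilylation frees the C16 hydroxyl, which is cis to C18 and adds to the aldehyde to give the five-membered hemiacetal (ring D at the lactol level).

**Step 9**
Reactants: 14 lactol
Product: 15 2-(benzyloxymethyl)-8,8-dimethyl-2-[(R)-2-(methoxymethyl)pyrrolidine-1-carbonyl]-6-oxabicyclo[3.2.1]octan-3-one (rings C and D; carboxamide on C13 cis to C18)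
Conditions: Et3SiH, BF3·OEt2, CH2Cl2, −78 to −20 °C
Reagents that add atoms: none
Why: Ionic hydrogenation of a lactol: BF3 ionises C18 to the oxocarbenium ion, which the silane reduces to the cyclic ether, while ketone, amide and benzyl ether should not react at this temperature.

**Step 10**
Reactants: 15 keto amide
Product: 16 diol (C1 as CH2OH on C13; C14 as CHOH, epimer mixture; C12 as CH2OBn)
Conditions: LiNH2BH3 (from BH3·NH3, n-BuLi), THF, 0 to 23 °C; aqueous HCl work-up
Reagents that add atoms: none
Why: Reduction of a tertiary amide to the primary alcohol with lithium amidotrihydroborate, a reagent known to reduce α-quaternary tertiary amides with C–N cleavage; the C14 ketone is reduced as well and is restored in step 11.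

**Step 11**
Reactants: 16 diol
Product: 17 keto aldehyde (C1 formyl and CH2OBn on C13; C14 ketone)
Conditions: triacetoxyperiodinane (1,1,1-triacetoxy-1,1-dihydro-1,2-benziodoxol-3(1H)-one), CH2Cl2, 23 °C
Reagents that add atoms: none
Why: Periodinane oxidation of the primary and the secondary alcohol under neutral conditions; C13 carries no hydrogen, so the β-keto aldehyde cannot epimerise.

**Step 12**
Reactants: 17 benzyl ether
Product: 18 hydroxy keto aldehyde (C12 as CH2OH)
Conditions: H2 (1 atm), Pd/C, EtOAc, 23 °C
Reagents that add atoms: none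
Why: Hydrogenolysis of the benzyl ether; the hindered aliphatic aldehyde and the ketone should not be reduced over palladium on carbon in ethyl acetate.

**Step 13**
Reactants: 18 hydroxy keto aldehyde; 19 diethylphosphonoacetic acid
Product: 20 phosphonoacetate ester on C12–O (C1 formyl and C14 ketone retained)
Conditions: DCC, DMAP (cat.), CH2Cl2, 0 to 23 °C
Reagents that add atoms: none
Why: Steglich esterification of the primary neopentyl alcohol; no base strong enough for retro-aldol loss of formaldehyde is present.

**Step 14**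
Reactants: 20 phosphonoacetate aldehyde
Product: 21 spiro enelactone (5,6-dihydro-2H-pyran-2-one with C1=C2, spiro at C13 to the 8,8-dimethyl-6-oxabicyclo[3.2.1]octan-3-one; C1 cis to C18)
Conditions: LiCl, iPr2NEt, MeCN, 23 °C
Reagents that add atoms: none
Why: Intramolecular Horner–Wadsworth–Emmons reaction under mild LiCl/amine conditions closes ring B; the aldehyde is far more electrophilic than the hindered C14 ketone, and the six-membered ring enforces the Z C1=C2 bond.

**Step 15**
Reactants: 21 enelactone; 22 2-(trimethylsilyloxy)buta-1,3-diene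
Product: 23 cycloadduct (ring A cis-fused to ring B; C4=C5 enol ether with OSiMe3 on C5; ring A carbons C3 and C6 on the C14 face of the lactone)
Conditions: 22 (5 equiv), BHT, CH2Cl2, 13 kbar, 40 °C
Reagents that add atoms: none
Why: Normal-demand Diels–Alder reaction: the Z-enoate gives the cis ring fusion, the diene terminus next to the siloxy carbon bonds to the β-carbon C1 (oxygen para to the carbonyl-bearing C2), and the diene is expected to approach from the flat C14 carbonyl flank of the spiro centre, not the C19 flank, which carries C18 and the gem-dimethyl carbon.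

**Step 16**
Reactants: 23 trimethylsilyl enol ether; 24 methyl (E)-but-2-en-1-yl carbonate
Product: 25 diketone lactone (C5 ketone; C4 bearing (S)-but-3-en-2-yl, trans to the C2–C11 bond and equatorial)
Conditions: [Ir(cod)Cl]2 (2 mol %), BINOL-derived N,N-bis(1-phenylethyl)phosphoramidite (4 mol %), CsF (cat.), ZnF2 (cat.), DME, 50 °C; then DBU (cat.), CH2Cl2, 23 °C
Reagents that add atoms: none
Why: Iridium-catalysed branched-selective allylic substitution (Tsuji–Trost type) of a silyl enol ether: the fluoride-released enolate attacks the substituted terminus of the crotyl iridium complex, the ligand enantiomer is chosen to set C7, and C4 is alkylated anti to the axial C2–C11 bond and, being α to the C5 ketone, can equilibrate to the same equatorial isomer.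

**Step 17**
Reactants: 25 diketone lactone
Product: 27 C5-methylene compound (C4 bearing (S)-but-3-en-2-yl; C14 ketone and lactone intact), via tosylhydrazone 26 (not isolated)
Conditions: TsNHNH2, MeOH, 23 °C; then catecholborane, CHCl3, 0 °C; NaOAc·3H2O, reflux
Reagents that add atoms: p-toluenesulfonyl hydrazide, Cc1ccc(cc1)S(=O)(=O)NN (its atoms stay only in 26)
Why: Tosylhydrazone reduction (a mild Wolff–Kishner equivalent): the hydrazone should form only at the unhindered C5 ketone and not at C14 beside quaternary C13, and hydride delivery followed by loss of sulfinate and N2 gives the methylene group without touching lactone or alkene.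

**Step 18**
Reactants: 27 vinyl compound
Product: 29 target acid CNP0152427.1, via aldehyde 28 (not isolated)
Conditions: O3, CH2Cl2, −78 °C; PPh3; then NaClO2, NaH2PO4, 2-methylbut-2-ene, t-BuOH/H2O, 23 °C
Reagents that add atoms: ozone, [O-][O+]=O; sodium chlorite, [Na+].[O-]Cl=O
Why: Ozonolysis of the terminal vinyl group and Pinnick oxidation of the resulting α-branched aldehyde under buffered conditions give the carboxylic acid without epimerising C7.

**Compound list**
1 | 2-methoxybenzoyl chloride | COc1ccccc1C(Cl)=O | starting material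
2 | (R)-2-(methoxymethyl)pyrrolidine | COC[C@H]1CCCN1 | starting material
3 | (R)-(2-methoxyphenyl)[2-(methoxymethyl)pyrrolidin-1-yl]methanone | COc1ccccc1C(=O)N1CCC[C@@H]1COC | intermediate
4 | benzyl chloromethyl ether | ClCOCc1ccccc1 | starting material
5 | [(R)-1-(benzyloxymethyl)-2-methoxycyclohexa-2,5-dien-1-yl][(R)-2-(methoxymethyl)pyrrolidin-1-yl]methanone | COC1=CCC=C[C@]1(COCc2ccccc2)C(=O)N3CCC[C@@H]3COC | intermediate
6 | (R)-2-(benzyloxymethyl)-2-[(R)-2-(methoxymethyl)pyrrolidine-1-carbonyl]cyclohex-3-en-1-one | O=C1CCC=C[C@]1(COCc2ccccc2)C(=O)N3CCC[C@@H]3COC | intermediate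
7 | [(R)-1-(benzyloxymethyl)-2-(trimethylsilyloxy)cyclohexa-2,5-dien-1-yl][(R)-2-(methoxymethyl)pyrrolidin-1-yl]methanone | C[Si](C)(C)OC1=CCC=C[C@]1(COCc2ccccc2)C(=O)N3CCC[C@@H]3COC | intermediate
8 | (R)-6-(benzyloxymethyl)-6-[(R)-2-(methoxymethyl)pyrrolidine-1-carbonyl]cyclohexa-2,4-dien-1-one | O=C1C=CC=C[C@]1(COCc2ccccc2)C(=O)N3CCC[C@@H]3COC | intermediate
9 | isobutyraldehyde | CC(C)C=O | starting material
10 | tert-butyldimethyl(2-methylprop-1-enyloxy)silane | CC(C)=CO[Si](C)(C)C(C)(C)C | intermediate
11 | 3-(benzyloxymethyl)-7-(tert-butyldimethylsilyloxy)-8,8-dimethyl-3-[(R)-2-(methoxymethyl)pyrrolidine-1-carbonyl]bicyclo[2.2.2]oct-5-en-2-one; silyloxy and carboxamide syn to the etheno bridge | O=C1[C@@H]2C=C[C@@H](C(C)(C)[C@H]2O[Si](C)(C)C(C)(C)C)[C@]1(COCc3ccccc3)C(=O)N4CCC[C@@H]4COC | intermediate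
12 | ring C dialdehyde: cyclohexanone with formyl groups on C15 and C19, silyloxy on C16 | O=C1[C@H](C=O)[C@H](O[Si](C)(C)C(C)(C)C)C(C)(C)[C@H](C=O)[C@]1(COCc2ccccc2)C(=O)N3CCC[C@@H]3COC | intermediate
13 | ring C keto aldehyde: C15 methylene, C16 silyloxy, C19 formyl (C18) cis to the C16 oxygen | O=C1C[C@H](O[Si](C)(C)C(C)(C)C)C(C)(C)[C@H](C=O)[C@]1(COCc2ccccc2)C(=O)N3CCC[C@@H]3COC | intermediate
14 | lactol: 2-(benzyloxymethyl)-7-hydroxy-8,8-dimethyl-2-[(R)-2-(methoxymethyl)pyrrolidine-1-carbonyl]-6-oxabicyclo[3.2.1]octan-3-one, anomer mixture | O=C1C[C@@H]2OC(O)[C@@H](C2(C)C)[C@]1(COCc3ccccc3)C(=O)N4CCC[C@@H]4COC | intermediate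
15 | 2-(benzyloxymethyl)-8,8-dimethyl-2-[(R)-2-(methoxymethyl)pyrrolidine-1-carbonyl]-6-oxabicyclo[3.2.1]octan-3-one; carboxamide cis to C18 | O=C1C[C@@H]2OC[C@@H](C2(C)C)[C@]1(COCc3ccccc3)C(=O)N4CCC[C@@H]4COC | intermediate
16 | 2-(benzyloxymethyl)-2-(hydroxymethyl)-8,8-dimethyl-6-oxabicyclo[3.2.1]octan-3-ol; CH2OH cis to C18; C14 epimer mixture | OC1C[C@@H]2OC[C@@H](C2(C)C)[C@]1(COCc3ccccc3)CO | intermediate
17 | 2-(benzyloxymethyl)-8,8-dimethyl-3-oxo-6-oxabicyclo[3.2.1]octane-2-carbaldehyde; formyl cis to C18 | O=C1C[C@@H]2OC[C@@H](C2(C)C)[C@]1(COCc3ccccc3)C=O | intermediate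
18 | 2-(hydroxymethyl)-8,8-dimethyl-3-oxo-6-oxabicyclo[3.2.1]octane-2-carbaldehyde | O=C1C[C@@H]2OC[C@@H](C2(C)C)[C@]1(CO)C=O | intermediate
19 | diethylphosphonoacetic acid | CCOP(=O)(CC(=O)O)OCC | starting material
20 | (2-formyl-8,8-dimethyl-3-oxo-6-oxabicyclo[3.2.1]octan-2-yl)methyl 2-(diethoxyphosphoryl)acetate | O=C1C[C@@H]2OC[C@@H](C2(C)C)[C@]1(COC(=O)CP(=O)(OCC)OCC)C=O | intermediate
21 | spiro enelactone: 5,6-dihydro-2H-pyran-2-one (C1=C2) spiro at C13 to 8,8-dimethyl-6-oxabicyclo[3.2.1]octan-3-one | O=C1C[C@@H]2OC[C@@H](C2(C)C)[C@@]13COC(=O)C=C3 | intermediate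
22 | 2-(trimethylsilyloxy)buta-1,3-diene | C=CC(=C)O[Si](C)(C)C | starting material
23 | cycloadduct: cis-fused rings A and B, C5 trimethylsilyl enol ether (C4=C5), rings C and D as in 21 | C1=C(O[Si](C)(C)C)C[C@@H]2[C@H](C1)C(=O)OC[C@]21C(=O)C[C@@H]2OC[C@H]1C2(C)C | intermediate
24 | methyl (E)-but-2-en-1-yl carbonate | C/C=C/COC(=O)OC | starting material
25 | C5-ketone with (S)-but-3-en-2-yl on C4 (equatorial, trans to the C2–C11 bond) | C[C@@H](C=C)[C@@H]1C(=O)C[C@@H]2[C@H](C1)C(=O)OC[C@]21C(=O)C[C@@H]2OC[C@H]1C2(C)C | intermediate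
26 | C5 p-toluenesulfonylhydrazone of 25 | C[C@@H](C=C)[C@@H]1C(=NNS(=O)(=O)c3ccc(C)cc3)C[C@@H]2[C@H](C1)C(=O)OC[C@]21C(=O)C[C@@H]2OC[C@H]1C2(C)C | intermediate
27 | C5-methylene compound with (S)-but-3-en-2-yl on C4 | C[C@@H](C=C)[C@@H]1CC[C@@H]2[C@H](C1)C(=O)OC[C@]21C(=O)C[C@@H]2OC[C@H]1C2(C)C | intermediate
28 | (R)-2-substituted propanal (C9 as aldehyde) | C[C@@H](C=O)[C@@H]1CC[C@@H]2[C@H](C1)C(=O)OC[C@]21C(=O)C[C@@H]2OC[C@H]1C2(C)C | intermediate
29 | CNP0152427.1, (R)-2-substituted propanoic acid on C4 of the tetracyclic keto lactone ether | C[C@@H](C(=O)O)[C@@H]1CC[C@@H]2[C@H](C1)C(=O)OC[C@]21C(=O)C[C@@H]2OC[C@H]1C2(C)C | target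

**Step count and risks**
Total step count: 18. Longest linear sequence: 17 steps (steps 1–4 and 6–18; step 5 is a one-step branch).

Steps most likely to fail:

1. Step 6. The enol ether may add to the face of 8 that carries the carboxamide instead of the CH2OBn face (loss or reversal of facial control), and addition of the hindered alkene may be slow enough for the dienone to dimerise. High pressure is the answer to the second problem. The fallback answers the first by exchanging the roles of the two one-carbon arms on C13 and using the enantiomeric auxiliary. It sets out from 1. Acylation of (S)-2-(methoxymethyl)pyrrolidine gives the enantiomeric amide F1. Birch reduction–alkylation with 4 gives the dienyl methyl ether F2, and acid hydrolysis gives the enone F3. Silylation to the trimethylsilyl enol ether F4 and Saegusa–Ito oxidation give the dienone F5. Cycloaddition with 10, now on the carboxamide face, gives the cycloadduct F6, in which CH2OBn is syn to the etheno bridge. Ozonolysis to the dialdehyde F7 and deformylation give the keto aldehyde F8. Desilylation gives the lactol F9, and silane reduction gives the bicyclic ether F10. Lithium amidotrihydroborate gives the diol F11, whose new CH2OH is now the lactone arm C12. Steglich esterification of this primary alcohol with 19 gives the phosphonoacetate F12, and hydrogenolysis gives the diol F13. Oxidation of both hydroxyl groups with triacetoxyperiodinane comes back to the route at 20.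

2. Step 15. Cycloaddition at the neopentyl carbon C1 may be sluggish, with decomposition of the siloxydiene, and the diene may approach from the C19 flank of the spiro centre. The fallback delivers the diene from the C14 oxygen through a temporary silicon tether. It sets out from 21. Luche reduction (NaBH4, CeCl3·7H2O, MeOH, −78 °C) of the C14 ketone gives the alcohol F14. Treatment with iPr2Si(OTf)2 and 2,6-lutidine, then methyl vinyl ketone and Et3N, gives the silicon-tethered siloxydiene F15. Heating in toluene should give, by intramolecular Diels–Alder reaction from the C14 side, the bridged silyl enol ether F16. Iridium-catalysed allylation with 24 as in step 16, followed by aqueous HF, gives the hydroxy ketone F17. Oxidation with triacetoxyperiodinane comes back to the route at 25.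

3. Step 16. The enolate may attack the unsubstituted allyl terminus (linear product), the enol ether may be protodesilylated before C–C bond formation, or control at C7 may be weak. The fallback removes the regiochemical question with a symmetrical allyl unit. It sets out from 23. Tsuji–Trost allylation with racemic (E)-pent-3-en-2-yl methyl carbonate, Pd2(dba)3 and the C2-symmetric N,N'-(cyclohexane-1,2-diyl)bis(2-diphenylphosphinobenzamide) ligand gives the pentenyl ketone F18. Tosylhydrazone F19 is formed and reduced with catecholborane as in step 17 to the C5-methylene compound F20. Ozonolysis of the propenyl group comes back to the route at 28, which is oxidised to 29 as in step 18.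

**Further compounds**
F1 | step 6 | (S)-(2-methoxyphenyl)[2-(methoxymethyl)pyrrolidin-1-yl]methanone | COc1ccccc1C(=O)N1CCC[C@H]1COC
F2 | step 6 | enantiomer of 5 | COC1=CCC=C[C@]1(C(=O)N2CCC[C@H]2COC)COCc3ccccc3
F3 | step 6 | enantiomer of 6 | O=C1CCC=C[C@]1(C(=O)N2CCC[C@H]2COC)COCc3ccccc3
F4 | step 6 | enantiomer of 7 | C[Si](C)(C)OC1=CCC=C[C@]1(C(=O)N2CCC[C@H]2COC)COCc3ccccc3
F5 | step 6 | enantiomer of 8 | O=C1C=CC=C[C@]1(C(=O)N2CCC[C@H]2COC)COCc3ccccc3
F6 | step 6 | bicyclo[2.2.2]octenone with CH2OBn syn to the etheno bridge and the (S)-auxiliary carboxamide syn to the C16–C20 bridge | O=C1[C@@H]2C=C[C@@H](C(C)(C)[C@H]2O[Si](C)(C)C(C)(C)C)[C@]1(C(=O)N3CCC[C@H]3COC)COCc4ccccc4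
F7 | step 6 | dialdehyde from F6 | O=C1[C@H](C=O)[C@H](O[Si](C)(C)C(C)(C)C)C(C)(C)[C@H](C=O)[C@]1(C(=O)N2CCC[C@H]2COC)COCc3ccccc3
F8 | step 6 | keto aldehyde from F7 | O=C1C[C@H](O[Si](C)(C)C(C)(C)C)C(C)(C)[C@H](C=O)[C@]1(C(=O)N2CCC[C@H]2COC)COCc3ccccc3
F9 | step 6 | lactol with CH2OBn cis to C18 | O=C1C[C@@H]2OC(O)[C@@H](C2(C)C)[C@]1(C(=O)N3CCC[C@H]3COC)COCc4ccccc4
F10 | step 6 | bicyclic ether with CH2OBn cis to C18 | O=C1C[C@@H]2OC[C@@H](C2(C)C)[C@]1(C(=O)N3CCC[C@H]3COC)COCc4ccccc4
F11 | step 6 | diol, C13 epimer of 16 (CH2OBn cis to C18) | OC1C[C@@H]2OC[C@@H](C2(C)C)[C@]1(CO)COCc3ccccc3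
F12 | step 6 | phosphonoacetate of the primary alcohol of F11 | OC1C[C@@H]2OC[C@@H](C2(C)C)[C@]1(COC(=O)CP(=O)(OCC)OCC)COCc3ccccc3
F13 | step 6 | debenzylated diol from F12 | OC1C[C@@H]2OC[C@@H](C2(C)C)[C@]1(COC(=O)CP(=O)(OCC)OCC)CO
F14 | step 15 | C14 alcohol of enelactone 21 | OC1C[C@@H]2OC[C@@H](C2(C)C)[C@@]13COC(=O)C=C3
F15 | step 15 | diisopropylsilyl-tethered 2-siloxybutadiene on the C14 oxygen | C=CC(=C)O[Si](C(C)C)(C(C)C)OC1C[C@@H]2OC[C@@H](C2(C)C)[C@@]13COC(=O)C=C3
F16 | step 15 | intramolecular cycloadduct, C5 enol ether bridged through silicon to the C14 oxygen | C1=C(O[Si]2(C(C)C)C(C)C)C[C@@H]3[C@H](C1)C(=O)OC[C@]34C(O2)C[C@@H]5OC[C@H]4C5(C)C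
F17 | step 15 | C14 alcohol of 25 | C[C@@H](C=C)[C@@H]1C(=O)C[C@@H]2[C@H](C1)C(=O)OC[C@]21C(O)C[C@@H]2OC[C@H]1C2(C)C
F18 | step 16 | (E)-pent-3-en-2-yl analogue of 25 | C[C@@H](/C=C/C)[C@@H]1C(=O)C[C@@H]2[C@H](C1)C(=O)OC[C@]21C(=O)C[C@@H]2OC[C@H]1C2(C)C
F19 | step 16 | C5 p-toluenesulfonylhydrazone of F18 | C[C@@H](/C=C/C)[C@@H]1C(=NNS(=O)(=O)c3ccc(C)cc3)C[C@@H]2[C@H](C1)C(=O)OC[C@]21C(=O)C[C@@H]2OC[C@H]1C2(C)C
F20 | step 16 | (E)-pent-3-en-2-yl analogue of 27 | C[C@@H](/C=C/C)[C@@H]1CC[C@@H]2[C@H](C1)C(=O)OC[C@]21C(=O)C[C@@H]2OC[C@H]1C2(C)C
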